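**Plan**

- Retrosynthesis: the 14-membered ring of 31 is cut at C10–C11 (ring CH2 to the methyl-bearing carbon of the 11E alkene), then at the C1=C2 alkene (olefination) and at C6–C7 (ring CH2 to the methyl-bearing carbon of the 7Z alkene); the side chain is cut at its allyl–prenyl CH2–CH2 bond.
- Enabling feature: C11 is the fully substituted sp2 carbon of an E-trisubstituted alkene and C10 is an unactivated CH2 homoallylic to C7=C8, so the open form is an E-alkenyl iodide plus an alk-4-enoic acid whose CO2H sits on C10 and leaves as CO2; C6–C7 has the same pattern.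
- Forward, core: the cyclohexane ring of limonene-1,2-diol supplies C2–C6 with C4; its isopropenyl group is prenylated, then glycol cleavage and a haloform reaction give C2 as a masked aldehyde and a carboxyl group on C6.
- Forward, chain joining: decarboxylative alkenylation (C6–C7) with a Z-iodoalkenoate, Still–Gennari olefination (C1=C2) with a phosphonate carrying the E-alkenyl iodide, selective saponification, electrochemical decarboxylative ring closure (C10–C11), ester reduction.
- Stereochemistry: C4 (R) is C4 of the diol and is never α to a carbonyl; 7Z comes from a Z-selective iodo-Wittig reaction, 11E from syn hydrozirconation, 1Z from the Still–Gennari step; both alkenyl iodides are coupled with retention.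

Key step: step 13

Remark: ring atoms are numbered as in the name of 31 (C1 carries CH2OH, C4 the side chain, C7 and C11 the methyl groups); commercial diol 1 is taken as enantiopure.

**Route**

Step 1
Reactants: 1 (1S,2S,4R)-1-methyl-4-(prop-1-en-2-yl)cyclohexane-1,2-diol
Product: 2 (3aS,5R,7aS)-2,2,7a-trimethyl-5-(prop-1-en-2-yl)hexahydro-1,3-benzodioxole (trans-fused acetonide of 1)
Conditions: 2-methoxypropene, cat. PPTS, CH2Cl2, 0 °C → rt
Reagents that add atoms: 2-methoxypropene, COC(C)=C
Why: Acid-catalysed ketalisation of the trans-diol (which can reach the diequatorial chair) masks the future aldehyde and ketone carbons as a base-stable ring, so that only the isopropenyl group carries accessible allylic hydrogens in step 2; no stereocentre is touched.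

Step 2
Reactants: 2 acetonide; 3 1-bromo-3-methylbut-2-ene (prenyl bromide)
Product: 5 (3aS,5R,7aS)-2,2,7a-trimethyl-5-(6-methylhepta-1,5-dien-2-yl)hexahydro-1,3-benzodioxole, via allylpotassium 4 (not isolated)
Conditions: n-BuLi, KOt-Bu, THF/hexane, −78 → −50 °C; then 3, −78 °C → rt
Reagents that add atoms: none
Why: Allylic metalation by the n-BuLi/KOt-Bu superbase removes a proton from the isopropenyl methyl group, and the 2-substituted allyl anion (two equivalent CH2 termini) is alkylated at the primary carbon of the allylic bromide (SN2), a known metalation–alkylation of limonene-type isopropenyl groups; the future C4 is untouched.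

Step 3
Reactants: 5 prenylated acetonide
Product: 8 (5R)-7,7-dimethoxy-5-(6-methylhepta-1,5-dien-2-yl)heptan-2-one, via diol 6 (not isolated), via keto aldehyde 7 (not isolated)
Conditions: H5IO6, THF/H2O, 0 °C → rt; extractive work-up; then HC(OMe)3, cat. CeCl3·7H2O, MeOH, rt
Reagents that add atoms: trimethyl orthoformate, COC(OC)OC
Why: Periodic acid hydrolyses the strained trans-fused acetonide and cleaves the liberated glycol (Malaprade cleavage) without touching the alkenes, and the aldehyde, far more electrophilic than the methyl ketone, is then acetalised selectively; the stereocentre is β to the aldehyde and γ to the ketone and cannot epimerise.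

Step 4
Reactants: 8 keto acetal
Product: 9 (4R)-6,6-dimethoxy-4-(6-methylhepta-1,5-dien-2-yl)hexanoic acid
Conditions: NaOBr (Br2, NaOH), 1,4-dioxane/H2O, 0 °C; Na2SO3; then NaH2PO4 to pH 5
Reagents that add atoms: sodium hydroxide, [Na+].[OH-]
Why: Haloform reaction: the methyl group is tribrominated through the enolate and hydroxide cleaves the tribromomethyl ketone, which leaves a carboxyl group on the future ring carbon C6; isolated alkenes are inert to hypobromite in strong base and the acetal is base-stable.

Step 5
Reactants: 10 methyl 4-oxobutanoate; 11 ethyltriphenylphosphonium iodide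
Product: 15 methyl (4Z)-5-iodohex-4-enoate, via ethylidene ylide 12 (not isolated), via iodophosphonium iodide 13 (not isolated), via iodo ylide 14 (not isolated)
Conditions: 11, n-BuLi, THF, −78 °C → rt; I2, −78 °C; NaN(SiMe3)2, −78 °C; then 10, −78 → −20 °C
Reagents that add atoms: iodine, [I][I]
Why: Stork–Zhao-type α-iodo Wittig olefination: the non-stabilised 1-iodoethylidene ylide adds to the aldehyde under kinetic control and should give the Z-2-iodoalk-2-ene (iodine cis to the ester-bearing chain), which fixes the later 7Z ring alkene.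

Step 6
Reactants: 9 acetal acid; 15 Z-alkenyl iodide
Product: 17 methyl (4Z,8R)-10,10-dimethoxy-5-methyl-8-(6-methylhepta-1,5-dien-2-yl)dec-4-enoate, via N-acyloxyphthalimide 16 (not isolated)
Conditions: N-hydroxyphthalimide, DIC, cat. DMAP, CH2Cl2, rt; then 15, NiCl2·6H2O (20 mol %), 2,2′-bipyridine, AgNO3 (0.3 equiv), DMF, Mg anode/RVC cathode, constant current, rt
Reagents that add atoms: none
Why: Nickel-electrocatalytic decarboxylative alkenylation of a redox-active N-acyloxyphthalimide with an alkenyl iodide (known reaction type): reduction fragments the ester to CO2 and a primary radical at the future C6, the alkenylnickel species formed from 15 captures it, and reductive elimination forms the C(sp3)–C(sp2) bond with retention of the Z geometry; acetal, ester and remote alkenes are spectators.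

Step 7
Reactants: 17 ester acetal
Product: 18 methyl (4Z,8R)-5-methyl-8-(6-methylhepta-1,5-dien-2-yl)-10-oxodec-4-enoate
Conditions: PPTS, acetone/H2O, 45 °C
Reagents that add atoms: water, O
Why: Mild acid-catalysed acetal hydrolysis frees the aldehyde while the methyl ester and the tri- and 1,1-disubstituted alkenes survive; the stereocentre is β to the carbonyl and is not epimerisable.

Step 8
Reactants: 19 pent-3-yn-1-ol
Product: 21 (3E)-4-iodopent-3-en-1-ol, via alkenylzirconocene 20 (not isolated)
Conditions: Cp2Zr(H)Cl (2.5 equiv), THF, rt → 45 °C; then I2, 0 °C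
Reagents that add atoms: iodine, [I][I]
Why: Syn hydrozirconation (the first equivalent is consumed by the hydroxyl group) places zirconium, after equilibration by the excess reagent, on the less hindered methyl-bearing alkyne carbon, and iodinolysis with retention should give the E-alkenyl iodide that fixes the 11E ring alkene.

Step 9
Reactants: 21 iodo alcohol
Product: 22 (2E)-2,5-diiodopent-2-ene
Conditions: I2, PPh3, imidazole, CH2Cl2, 0 °C
Reagents that add atoms: iodine, [I][I]
Why: Appel-type iodination converts the primary alcohol into the iodide by SN2 displacement of the alkoxyphosphonium ion; the alkenyl iodide is inert.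

Step 10
Reactants: 22 diiodide; 23 methyl bis(2,2,2-trifluoroethyl)phosphonoacetate
Product: 25 methyl (5E)-2-[bis(2,2,2-trifluoroethoxy)phosphoryl]-6-iodohept-5-enoate, via sodium phosphonoacetate 24 (not isolated)
Conditions: NaH, DMF, 0 °C; then 22, rt
Reagents that add atoms: none
Why: C-alkylation of the stabilised phosphonoacetate anion by the primary iodide (SN2); the anion is weakly basic, which limits E2 elimination of the homoallylic iodide, and the alkenyl iodide does not react.

Step 11
Reactants: 18 aldehyde ester; 25 phosphonate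
Product: 27 dimethyl (2Z,5R,8Z)-2-[(3E)-4-iodopent-3-en-1-yl]-8-methyl-5-(6-methylhepta-1,5-dien-2-yl)dodeca-2,8-dienedioate, via potassium phosphonate 26 (not isolated)
Conditions: 25, KN(SiMe3)2, 18-crown-6, THF, −78 °C; then 18, −78 °C
Reagents that add atoms: none
Why: Still–Gennari olefination: the bis(trifluoroethyl) phosphonate anion with a dissociated potassium counter-ion adds to the aldehyde and eliminates rapidly from the kinetic adduct, which should give the Z-enoate (ester cis to the chain that carries the stereocentre, as the CH2OH group of the target requires); the saturated ester is untouched and the stereocentre is not α to the carbonyl.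

Step 12
Reactants: 27 diester
Product: 28 (4Z,8R,10Z,14E)-15-iodo-11-(methoxycarbonyl)-5-methyl-8-(6-methylhepta-1,5-dien-2-yl)hexadeca-4,10,14-trienoic acid
Conditions: LiOH, THF/H2O, 0 °C; then aq. HCl to pH 3
Reagents that add atoms: lithium hydroxide, [Li+].[OH-]
Why: Chemoselective saponification: hydroxide attacks the unhindered saturated methyl ester much faster than the α-branched, conjugated Z-enoate, so only the acid needed for the ring closure is freed.

Step 13
Reactants: 28 seco acid
Product: 30 methyl (1Z,4R,7Z,11E)-7,11-dimethyl-4-(6-methylhepta-1,5-dien-2-yl)cyclotetradeca-1,7,11-triene-1-carboxylate, via N-acyloxyphthalimide 29 (not isolated)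
Conditions: N-hydroxyphthalimide, DIC, cat. DMAP, CH2Cl2, rt; then syringe-pump addition to NiCl2·6H2O (30 mol %), 2,2′-bipyridine, AgNO3 (0.3 equiv), DMF, Mg anode/RVC cathode, constant current, rt, final concentration about 2 mM
Reagents that add atoms: none
Why: Proposed new method: the acid is converted into its N-acyloxyphthalimide, zerovalent nickel (bipyridine) inserts into the C11–I bond to give an alkenyl divalent nickel species, single-electron reduction of the redox-active ester at the silver-coated cathode or by low-valent nickel releases CO2 and the primary C10 radical, which is captured by the alkenylnickel end of the same chain, and reductive elimination from trivalent nickel forms C10–C11. The closest known reaction type is the intermolecular nickel-electrocatalytic decarboxylative alkenylation of N-acyloxyphthalimides with alkenyl iodides (as in step 6) and, for ring closure through an alkenylmetal, the Nozaki–Hiyama–Kishi macrocyclisation; the intramolecular, macrocyclising variant is the new element. The 14-membered ring closes by radical capture at the metal to a 15-membered nickelacycle followed by ring-contracting C(sp2)–C(sp3) reductive elimination, not by radical addition to an alkene. No stereocentre is formed, C4 is remote from both reacting ends, and the E geometry at C11=C12 is carried over from the configurationally stable alkenylnickel. The step needs ring closure to beat intermolecular capture and hydrogen-atom quenching, which slow addition at millimolar concentration should secure, helped by the cis-trisubstituted alkene (C7=C8) that folds the chain; it also needs the homoallylic C10 radical to be captured before reversible 3-exo closure onto C7=C8 can scramble that alkene, and the α-branched enoate (nine-membered transition state) is too poor an acceptor to intercept the radical.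

Step 14
Reactants: 30 macrocyclic ester
Product: 31 [(1Z,4R,7Z,11E)-7,11-dimethyl-4-(6-methylhepta-1,5-dien-2-yl)cyclotetradeca-1,7,11-trien-1-yl]methanol
Conditions: i-Bu2AlH, CH2Cl2, −78 °C; aq. potassium sodium tartrate
Reagents that add atoms: none
Why: 1,2-Reduction of the conjugated methyl ester by i-Bu2AlH stops at the allylic alcohol, leaves the isolated alkenes untouched and does not change the geometry of the C1=C2 bond.

**Compound list**

1 | (1S,2S,4R)-1-methyl-4-(prop-1-en-2-yl)cyclohexane-1,2-diol (limonene-1,2-diol) | CC(=C)[C@@H]1CC[C@](C)(O)[C@@H](O)C1 | starting material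
2 | (3aS,5R,7aS)-2,2,7a-trimethyl-5-(prop-1-en-2-yl)hexahydro-1,3-benzodioxole | CC(=C)[C@@H]1CC[C@]2(C)OC(C)(C)O[C@H]2C1 | intermediate
3 | 1-bromo-3-methylbut-2-ene | CC(C)=CCBr | starting material
4 | potassium 2-[(3aS,5R,7aS)-2,2,7a-trimethylhexahydro-1,3-benzodioxol-5-yl]prop-2-en-1-ide | [K+].[CH2-]C(=C)[C@@H]1CC[C@]2(C)OC(C)(C)O[C@H]2C1 | intermediate
5 | (3aS,5R,7aS)-2,2,7a-trimethyl-5-(6-methylhepta-1,5-dien-2-yl)hexahydro-1,3-benzodioxole | CC(C)=CCCC(=C)[C@@H]1CC[C@]2(C)OC(C)(C)O[C@H]2C1 | intermediate
6 | (1S,2S,4R)-1-methyl-4-(6-methylhepta-1,5-dien-2-yl)cyclohexane-1,2-diol | CC(C)=CCCC(=C)[C@@H]1CC[C@](C)(O)[C@@H](O)C1 | intermediate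
7 | (3R)-3-(6-methylhepta-1,5-dien-2-yl)-6-oxoheptanal | CC(C)=CCCC(=C)[C@@H](CC=O)CCC(C)=O | intermediate
8 | (5R)-7,7-dimethoxy-5-(6-methylhepta-1,5-dien-2-yl)heptan-2-one | CC(C)=CCCC(=C)[C@@H](CC(OC)OC)CCC(C)=O | intermediate
9 | (4R)-6,6-dimethoxy-4-(6-methylhepta-1,5-dien-2-yl)hexanoic acid | CC(C)=CCCC(=C)[C@@H](CC(OC)OC)CCC(=O)O | intermediate
10 | methyl 4-oxobutanoate | COC(=O)CCC=O | starting material
11 | ethyltriphenylphosphonium iodide | CC[P+](c1ccccc1)(c1ccccc1)c1ccccc1.[I-] | starting material
12 | ethylidene(triphenyl)-λ5-phosphane | CC=P(c1ccccc1)(c1ccccc1)c1ccccc1 | intermediate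
13 | (1-iodoethyl)triphenylphosphonium iodide | CC(I)[P+](c1ccccc1)(c1ccccc1)c1ccccc1.[I-] | intermediate
14 | (1-iodoethylidene)triphenyl-λ5-phosphane | CC(I)=P(c1ccccc1)(c1ccccc1)c1ccccc1 | intermediate
15 | methyl (4Z)-5-iodohex-4-enoate | C/C(I)=C/CCC(=O)OC | intermediate
16 | 1,3-dioxoisoindolin-2-yl (4R)-6,6-dimethoxy-4-(6-methylhepta-1,5-dien-2-yl)hexanoate | CC(C)=CCCC(=C)[C@@H](CC(OC)OC)CCC(=O)ON1C(=O)c2ccccc2C1=O | intermediate
17 | methyl (4Z,8R)-10,10-dimethoxy-5-methyl-8-(6-methylhepta-1,5-dien-2-yl)dec-4-enoate | COC(=O)CC/C=C(/C)CC[C@H](CC(OC)OC)C(=C)CCC=C(C)C | intermediate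
18 | methyl (4Z,8R)-5-methyl-8-(6-methylhepta-1,5-dien-2-yl)-10-oxodec-4-enoate | COC(=O)CC/C=C(/C)CC[C@H](CC=O)C(=C)CCC=C(C)C | intermediate
19 | pent-3-yn-1-ol | CC#CCCO | starting material
20 | chloro{(2E)-5-[(chlorozirconocenyl)oxy]pent-2-en-2-yl}zirconocene (Cp2Zr(Cl) on C4 of the pentenyl chain and on oxygen) | C/C(=C\CCO[Zr](Cl)(C1C=CC=C1)C1C=CC=C1)[Zr](Cl)(C1C=CC=C1)C1C=CC=C1 | intermediate
21 | (3E)-4-iodopent-3-en-1-ol | C/C(I)=C\CCO | intermediate
22 | (2E)-2,5-diiodopent-2-ene | C/C(I)=C\CCI | intermediate
23 | methyl bis(2,2,2-trifluoroethyl)phosphonoacetate | COC(=O)CP(=O)(OCC(F)(F)F)OCC(F)(F)F | starting material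
24 | sodium salt of 23 (carbanion at C2) | [Na+].COC(=O)[CH-]P(=O)(OCC(F)(F)F)OCC(F)(F)F | intermediate
25 | methyl (5E)-2-[bis(2,2,2-trifluoroethoxy)phosphoryl]-6-iodohept-5-enoate (racemic at C2) | COC(=O)C(CC/C=C(\C)I)P(=O)(OCC(F)(F)F)OCC(F)(F)F | intermediate
26 | potassium salt of 25 (carbanion at C2) | [K+].COC(=O)[C-](CC/C=C(\C)I)P(=O)(OCC(F)(F)F)OCC(F)(F)F | intermediate
27 | dimethyl (2Z,5R,8Z)-2-[(3E)-4-iodopent-3-en-1-yl]-8-methyl-5-(6-methylhepta-1,5-dien-2-yl)dodeca-2,8-dienedioate | COC(=O)CC/C=C(/C)CC[C@H](C/C=C(/CC/C=C(\C)I)C(=O)OC)C(=C)CCC=C(C)C | intermediate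
28 | (4Z,8R,10Z,14E)-15-iodo-11-(methoxycarbonyl)-5-methyl-8-(6-methylhepta-1,5-dien-2-yl)hexadeca-4,10,14-trienoic acid | OC(=O)CC/C=C(/C)CC[C@H](C/C=C(/CC/C=C(\C)I)C(=O)OC)C(=C)CCC=C(C)C | intermediate
29 | 1,3-dioxoisoindolin-2-yl ester of 28 | O=C(CC/C=C(/C)CC[C@H](C/C=C(/CC/C=C(\C)I)C(=O)OC)C(=C)CCC=C(C)C)ON1C(=O)c2ccccc2C1=O | intermediate
30 | methyl (1Z,4R,7Z,11E)-7,11-dimethyl-4-(6-methylhepta-1,5-dien-2-yl)cyclotetradeca-1,7,11-triene-1-carboxylate | C=C(CCC=C(C)C)[C@H]1C/C=C(\C(=O)OC)CC/C=C(\C)CC/C=C(/C)CC1 | intermediate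
31 | [(1Z,4R,7Z,11E)-7,11-dimethyl-4-(6-methylhepta-1,5-dien-2-yl)cyclotetradeca-1,7,11-trien-1-yl]methanol | C=C(CCC=C(C)C)[C@H]1C/C=C(\CO)CC/C=C(\C)CC/C=C(/C)CC1 | target

**Step count and risks**

Total step count: 14 (10 in the main line, 1 for iodide 15, 3 for phosphonate 25).
Longest linear sequence: 10 steps (steps 1, 2, 3, 4, 6, 7, 11, 12, 13, 14).

Steps most likely to fail:

1. Step 13 (proposed new method). The radical may be captured by the alkenylnickel end of another molecule (oligomerisation), be reduced to the C–H compound before capture, or scramble the C7=C8 geometry through reversible cyclopropylcarbinyl formation. Fallback: the ring is closed at C1=C2 instead, and C10–C11 is made by the intermolecular form of the coupling. The fallback sets out from 17: saponification (LiOH, THF/H2O) should give the acetal acid F1, which is activated as its N-acyloxyphthalimide F2 and coupled with alkenyl iodide 25 under the conditions of step 6 to give the phosphonate acetal F3. Acetal hydrolysis (PPTS, acetone/H2O) should give the phosphonate aldehyde F4, whose potassium phosphonate F5 (K2CO3, 18-crown-6, toluene, high dilution) should undergo an intramolecular Still–Gennari-type Horner–Wadsworth–Emmons macrocyclisation. The fallback comes back to the route at 30.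

2. Step 2. The superbase may attack the acetonide or metalate elsewhere, and the allyl anion may give SN2′ or homocoupling products with the allylic bromide. Fallback: the polarity is reversed. The fallback sets out from 2: ene-type allylic chlorination of the isopropenyl group (Ca(OCl)2, solid CO2, CH2Cl2/H2O) should give the allylic chloride F6. Prenyl phenyl sulfone F7 (from 3 and PhSO2Na) is deprotonated with n-BuLi to the lithiated sulfone F8, which is alkylated by F6 to the coupled sulfone F9 (both epimers at the sulfonyl carbon). Palladium-catalysed hydride desulfonylation (PdCl2(dppp), LiBHEt3, THF) removes the sulfonyl group. The fallback comes back to the route at 5.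

3. Step 6. The primary radical may undergo 1,5-hydrogen shifts from the allylic or acetal C–H bonds before capture, and the Z-alkenylnickel may lose its geometry. Fallback: a two-electron coupling replaces the radical one. The fallback sets out from 9: the thiohydroxamate ester F10 (N-hydroxypyridine-2-thione, DCC) is photolysed with CHI3 (Barton decarboxylative iodination) to the primary iodide F11. Zinc insertion (Zn dust, LiCl, THF) gives the alkylzinc iodide F12, and Negishi coupling with 15 (Pd(PPh3)4, THF) should proceed with retention of the Z geometry. The fallback comes back to the route at 17.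

**Further compounds**

F1 | step 13 | (4Z,8R)-10,10-dimethoxy-5-methyl-8-(6-methylhepta-1,5-dien-2-yl)dec-4-enoic acid | OC(=O)CC/C=C(/C)CC[C@H](CC(OC)OC)C(=C)CCC=C(C)C
F2 | step 13 | 1,3-dioxoisoindolin-2-yl ester of F1 | O=C(CC/C=C(/C)CC[C@H](CC(OC)OC)C(=C)CCC=C(C)C)ON1C(=O)c2ccccc2C1=O
F3 | step 13 | methyl (5E,9Z,13R)-2-[bis(2,2,2-trifluoroethoxy)phosphoryl]-15,15-dimethoxy-6,10-dimethyl-13-(6-methylhepta-1,5-dien-2-yl)pentadeca-5,9-dienoate | COC(=O)C(CC/C=C(\C)CC/C=C(/C)CC[C@H](CC(OC)OC)C(=C)CCC=C(C)C)P(=O)(OCC(F)(F)F)OCC(F)(F)F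
F4 | step 13 | methyl (5E,9Z,13R)-2-[bis(2,2,2-trifluoroethoxy)phosphoryl]-6,10-dimethyl-13-(6-methylhepta-1,5-dien-2-yl)-15-oxopentadeca-5,9-dienoate | COC(=O)C(CC/C=C(\C)CC/C=C(/C)CC[C@H](CC=O)C(=C)CCC=C(C)C)P(=O)(OCC(F)(F)F)OCC(F)(F)F
F5 | step 13 | potassium salt of F4 (carbanion at C2) | [K+].COC(=O)[C-](CC/C=C(\C)CC/C=C(/C)CC[C@H](CC=O)C(=C)CCC=C(C)C)P(=O)(OCC(F)(F)F)OCC(F)(F)F
F6 | step 2 | (3aS,5R,7aS)-5-(3-chloroprop-1-en-2-yl)-2,2,7a-trimethylhexahydro-1,3-benzodioxole | ClCC(=C)[C@@H]1CC[C@]2(C)OC(C)(C)O[C@H]2C1
F7 | step 2 | (3-methylbut-2-en-1-yl) phenyl sulfone | CC(C)=CCS(=O)(=O)c1ccccc1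
F8 | step 2 | lithium salt of F7 (carbanion α to sulfur) | [Li+].CC(C)=C[CH-]S(=O)(=O)c1ccccc1
F9 | step 2 | (3aS,5R,7aS)-2,2,7a-trimethyl-5-[6-methyl-4-(phenylsulfonyl)hepta-1,5-dien-2-yl]hexahydro-1,3-benzodioxole | CC(C)=CC(CC(=C)[C@@H]1CC[C@]2(C)OC(C)(C)O[C@H]2C1)S(=O)(=O)c1ccccc1
F10 | step 6 | 2-thioxopyridin-1(2H)-yl (4R)-6,6-dimethoxy-4-(6-methylhepta-1,5-dien-2-yl)hexanoate | CC(C)=CCCC(=C)[C@@H](CC(OC)OC)CCC(=O)On1ccccc1=S
F11 | step 6 | (3S)-5-iodo-1,1-dimethoxy-3-(6-methylhepta-1,5-dien-2-yl)pentane (same spatial arrangement as in 9) | CC(C)=CCCC(=C)[C@@H](CC(OC)OC)CCI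
F12 | step 6 | [(3S)-5,5-dimethoxy-3-(6-methylhepta-1,5-dien-2-yl)pentyl]zinc iodide | CC(C)=CCCC(=C)[C@@H](CC(OC)OC)CC[Zn]I
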